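**Plan**
1. Cuts: first the two O–CH3 bonds that mask the phenols of the resorcinol ring. Then the single skeletal bond C2–C3, between the ketone carbon and the first CH2 of the unbranched C19 chain.
2. Enabling feature: the C2 carbonyl lies between two CH2 groups, the benzylic C1 on the 1,3,5-substituted benzene ring and the primary, unhindered C3. The target is therefore the formal cross-ketonisation product of two carboxylic acids, and C3–C21 is exactly icosanoic acid minus CO2, an odd chain from a cheap even fatty acid.
3. Both carbons are electrophilic at the acid level, so they are joined by a nickel-catalysed radical cross-electrophile coupling. Icosanoic acid serves as its redox-active N-hydroxyphthalimide ester (C19 radical donor) and the arylacetic acid as its S-2-pyridyl thioester (acyl donor).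
4. Forward order: each acid is activated (steps 1 and 2), the chain is joined to the arylacetyl unit (step 3, where all activating groups leave), and the two methyl ethers are cleaved (step 4). The benzene ring is bought and no ring is made.
5. Stereochemistry: the target has no stereocentre and no C=C bond, so nothing has to be set or preserved.

Key step: step 3

Assumption: 1, 3 and all reagents are bought. Because of the long chain, a THF-rich THF/DMA mixture is used in step 3 to keep 2 and 5 in solution.

Step 1
Reactants: 1 icosanoic acid (arachidic acid)
Product: 2 1,3-dioxoisoindolin-2-yl icosanoate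
Conditions: N-hydroxyphthalimide (1.05 equiv), N,N'-diisopropylcarbodiimide (1.1 equiv), 4-(dimethylamino)pyridine (0.1 equiv), CH2Cl2, rt
Reagents that add atoms: N-hydroxyphthalimide, O=C1c2ccccc2C(=O)N1O
Why: Carbodiimide (Steglich-type) esterification of an unhindered primary acid with the acidic N–OH group should install the redox-active ester that later releases CO2 and the C19 radical.

Step 2
Reactants: 3 2-(3,5-dimethoxyphenyl)acetic acid
Product: 4 S-(pyridin-2-yl) 2-(3,5-dimethoxyphenyl)ethanethioate
Conditions: 2,2'-dipyridyl disulfide (1.2 equiv), PPh3 (1.2 equiv), MeCN, rt
Reagents that add atoms: 2,2'-dipyridyl disulfide, c1ccc(SSc2ccccn2)nc1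
Why: The Mukaiyama redox condensation turns the acid into the S-2-pyridyl thioester under neutral conditions, so the acidic benzylic C1–H never meets a base and no ketene pathway opens, and the pyridyl nitrogen later guides nickel into the C(acyl)–S bond.

Step 3
Reactants: 2 1,3-dioxoisoindolin-2-yl icosanoate; 4 S-(pyridin-2-yl) 2-(3,5-dimethoxyphenyl)ethanethioate
Product: 5 1-(3,5-dimethoxyphenyl)henicosan-2-one
Conditions: NiBr2(dme) (10 mol %), dimethyl 2,2'-bipyridine-4,4'-dicarboxylate (10 mol %), Zn powder (2 equiv), ZnCl2 (1 equiv), THF/DMA, rt, N2; dilute aq HCl work-up
Reagents that add atoms: none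
Why: Zerovalent nickel carrying the electron-poor bipyridine inserts into the C(acyl)–S bond of 4, guided by the pyridyl nitrogen, to give an arylacetyl thiolate complex of divalent nickel, while the ZnCl2-activated ester 2 accepts one electron (from low-valent nickel or Zn), loses phthalimide anion and CO2 and releases the primary nonadecyl radical. The radical is captured at the acylnickel centre, reductive elimination from the resulting trivalent nickel forms the C2–C3 bond, and Zn returns the monovalent nickel left behind to the zerovalent state. The closest known reaction type is the nickel-catalysed decarboxylative cross-electrophile coupling of N-hydroxyphthalimide esters with S-2-pyridyl thioesters to unsymmetrical dialkyl ketones, applied here to an arylacetyl donor and a C19 radical. No ring is closed and no stereocentre is created. The step needs cross-coupling over homo-coupling, which is secured because the partners are activated by different mechanisms (two-electron insertion for the chelating thioester, one-electron fragmentation for the redox-active ester) and because the fatty acid rather than the arylacetic acid is the radical donor, giving an unstabilised primary radical that nickel traps fast instead of a persistent benzylic radical that would dimerise. It also needs the doubly activated C1–H2 group and the new ketone to survive, which the absence of any basic or nucleophilic carbon–metal reagent secures (no enolisation, no second addition), while room temperature and the chelating ligand hold back loss of CO from the arylacetyl nickel species.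

Step 4
Reactants: 5 1-(3,5-dimethoxyphenyl)henicosan-2-one
Product: 7 1-(3,5-dihydroxyphenyl)henicosan-2-one (target), via bis(dibromoboryl) ether 6 (not isolated)
Conditions: BBr3 (5 equiv), CH2Cl2, −78 °C to rt; then ice-water
Reagents that add atoms: boron tribromide, BrB(Br)Br (its boron and bromine are held only in 6 and are gone in 7)
Why: In this Lewis-acid aryl methyl ether cleavage (BBr3 demethylation) boron binds each methoxy oxygen, bromide removes the methyl group by SN2 and water hydrolyses the aryl borate 6, while the ketone only binds a further equivalent of BBr3 reversibly and the low temperature should suppress enolisation.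

**Compound list**
1 | icosanoic acid (arachidic acid) | CCCCCCCCCCCCCCCCCCCC(=O)O | starting material
2 | 1,3-dioxoisoindolin-2-yl icosanoate | CCCCCCCCCCCCCCCCCCCC(=O)ON1C(=O)c2ccccc2C1=O | intermediate
3 | 2-(3,5-dimethoxyphenyl)acetic acid | COc1cc(CC(=O)O)cc(OC)c1 | starting material
4 | S-(pyridin-2-yl) 2-(3,5-dimethoxyphenyl)ethanethioate | COc1cc(CC(=O)Sc2ccccn2)cc(OC)c1 | intermediate
5 | 1-(3,5-dimethoxyphenyl)henicosan-2-one | CCCCCCCCCCCCCCCCCCCC(=O)Cc1cc(OC)cc(OC)c1 | intermediate
6 | 1-[3,5-bis(dibromoboryloxy)phenyl]henicosan-2-one | CCCCCCCCCCCCCCCCCCCC(=O)Cc1cc(OB(Br)Br)cc(OB(Br)Br)c1 | intermediate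
7 | 1-(3,5-dihydroxyphenyl)henicosan-2-one | CCCCCCCCCCCCCCCCCCCC(=O)Cc1cc(O)cc(O)c1 | target

Total step count: 4. Longest linear sequence: 3 steps (3 to 4 to 5 to 7, or 1 to 2 to 5 to 7).

**Steps most likely to fail**

Risk A, the coupling of step 3.
- What may go wrong: cross-selectivity may be eroded by loss of CO from the arylacetyl nickel species, by dimerisation or hydrogen abstraction of the nonadecyl radical, or by reductive homocoupling of the thioester.
- Fallback: it makes the same bond by a polar rather than a radical event, sets out from 4 and comes back at 5.
- Commercial 1-bromononadecane is converted with Mg turnings in THF into nonadecylmagnesium bromide F1, which is added to 4 in THF at −78 °C. This is the known ketone synthesis from S-2-pyridyl thioesters and Grignard reagents.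
- Chelation of magnesium by the pyridyl nitrogen and the carbonyl oxygen should make addition faster than deprotonation at C1. It should also hold the tetrahedral adduct until the acidic quench, so 5 is released only at work-up and is not attacked a second time.

Risk B, the ether cleavage of step 4.
- What may go wrong: enolisation of the boron-bound ketone followed by aldol-type self-condensation, attack of the very electron-rich liberated ring on an activated carbonyl group, or incomplete cleavage of the second ether.
- Fallback: it changes the protecting group so that the last step is neutral, sets out from 3 and comes back at 7.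
- Compound 3 is demethylated before any ketone is present (48% aq HBr, AcOH, reflux) to 2-(3,5-dihydroxyphenyl)acetic acid F2.
- Benzylation (BnBr, K2CO3, DMF) should give benzyl 2-[3,5-bis(benzyloxy)phenyl]acetate F3, and saponification (LiOH, THF/H2O) gives 2-[3,5-bis(benzyloxy)phenyl]acetic acid F4.
- The conditions of step 2 give S-(pyridin-2-yl) 2-[3,5-bis(benzyloxy)phenyl]ethanethioate F5, and coupling with 2 under the conditions of step 3 gives 1-[3,5-bis(benzyloxy)phenyl]henicosan-2-one F6.
- Hydrogenolysis (H2, 10% Pd/C, EtOAc/EtOH, rt) should release 7 without touching the non-benzylic ketone.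

Risk C, the activation of step 2.
- What may go wrong: hydrolysis of the activated thioester during chromatography, poor separation from the phosphine-derived by-product, or self-condensation through the acidic C1–H.
- Fallback: it avoids any isolated activated ester, sets out from 3 and comes back at 5.
- Compound 3 is converted with (COCl)2 and catalytic DMF in CH2Cl2 into 2-(3,5-dimethoxyphenyl)acetyl chloride F7, which is used crude.
- F7 is joined directly to 2 by the known nickel-catalysed reductive ketone synthesis from redox-active esters and acid chlorides (NiCl2·6H2O, 4,4'-di-tert-butyl-2,2'-bipyridine, Zn powder, MeCN/THF, rt).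

**Further compounds**
F1 | step 3 | nonadecylmagnesium bromide | CCCCCCCCCCCCCCCCCCC[Mg]Br
F2 | step 4 | 2-(3,5-dihydroxyphenyl)acetic acid | OC(=O)Cc1cc(O)cc(O)c1
F3 | step 4 | benzyl 2-[3,5-bis(benzyloxy)phenyl]acetate | O=C(Cc1cc(OCc2ccccc2)cc(OCc2ccccc2)c1)OCc1ccccc1
F4 | step 4 | 2-[3,5-bis(benzyloxy)phenyl]acetic acid | OC(=O)Cc1cc(OCc2ccccc2)cc(OCc2ccccc2)c1
F5 | step 4 | S-(pyridin-2-yl) 2-[3,5-bis(benzyloxy)phenyl]ethanethioate | O=C(Cc1cc(OCc2ccccc2)cc(OCc2ccccc2)c1)Sc1ccccn1
F6 | step 4 | 1-[3,5-bis(benzyloxy)phenyl]henicosan-2-one | CCCCCCCCCCCCCCCCCCCC(=O)Cc1cc(OCc2ccccc2)cc(OCc2ccccc2)c1
F7 | step 2 | 2-(3,5-dimethoxyphenyl)acetyl chloride | COc1cc(CC(=O)Cl)cc(OC)c1
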